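(Readings and results are calculated from invented constants, noise included.)

common to all: left-handed substrate 0.084 M; right-handed substrate 0.084 M; gas 26 mM (held); free catalyst 5 mol%; impurity 1.6 mM
- spring: the very flask that is asked about, followed so far
- flask: time 4.0 h

spring run (percent of the left-handed substrate and right-handed substrate together charged)

| time / min | right-handed substrate / % | left-handed substrate / % | left-handed product / % |
|---|---|---|---|
| 15.0 | 48.9 | 48.9 | 1.6 |
| 30.0 | 49.0 | 43.9 | 6.0 |
| 50.0 | 46.6 | 39.4 | 10.8 |
| 60.0 | 45.5 | 36.6 | 13.1 |
| 80.0 | 44.1 | 33.4 | 16.3 |
| 90.0 | 44.1 | 33.3 | 17.9 |
| 120 | 38.7 | 26.3 | 22.1 |

(readings scatter by 1 percentage point)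

- free catalyst is single-handed; left-handed substrate and right-handed substrate are mirror images of each other, charged as a racemate, each of them at the stated concentration
- at the start none of reagent is dissolved
- candidate steps: free catalyst + impurity -> spent catalyst; left-handed substrate <-> right-handed substrate; gas <-> reagent; reagent + free catalyst + right-handed substrate -> free catalyst + right-handed product; reagent + free catalyst + left-handed substrate -> free catalyst + left-handed product

* whether the excess of right-handed substrate over left-handed substrate among what is left of the two reaches 95% by 4.0 h (yes / no)
* the highest excess of right-handed substrate over left-handed substrate among what is left of the two up to 4.0 h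

Left-handed substrate falls faster than right-handed substrate in this flask: at 120 min the readings stand at 26.3% against 38.7%.

How much faster? Both substrates meet the same reagent and the same free catalyst, so each is taken to fall in proportion to its own c, with the interconversion set aside. Time then drops out of one ratio: the split s, ln(part of left-handed substrate left) divided by ln(part of right-handed substrate left), the selectivity factor. Averaged over the last three readings against the scatter, the parts left of own charge are 62.0% and 84.6%, so s reads 2.86.

What does the wanted excess ask? If a part y of right-handed substrate is left, y^s of left-handed substrate is left, and the excess is their difference over their sum. So 95% asks y down to 13.9%.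

How far does the flask get? From 30.0 min to 120 min, the readings of ln c(left-handed substrate) fall at 0.342 h⁻¹. My reckoning holds this pseudo-first-order line to 4.0 h, which gives an estimate of 26.6% of the charge of left-handed substrate left. Through s, that goes with 62.9% of the charge of right-handed substrate, above the part required. My answer is no, and my top is the excess at the end, 40.6%.

The forecast says no and 36%, below my figure: “It is still rising at 4 h, so the top value is the 4 h value”.

The flask gives no and a top of 40.9%.

    free catalyst + impurity → spent catalyst (k = 30000 M⁻¹ h⁻¹)
    left-handed substrate ⇌ right-handed substrate (k = 0.0200 h⁻¹)
    gas ⇌ reagent, rate k3*(csat - [reagent]) (kL = 6.60 h⁻¹)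
    reagent + free catalyst + right-handed substrate → free catalyst + right-handed product (k = 2000 M⁻² h⁻¹)
    reagent + free catalyst + left-handed substrate → free catalyst + left-handed product (k = 6200 M⁻² h⁻¹)

At 4.00 h the flask keeps 26% of its left-handed substrate and 62% of its right-handed substrate. Put through s, that part of right-handed substrate gives 25.8% of left-handed substrate. The neighbour flask with 6.4 × 10⁻⁴ M of impurity keeps 53% of right-handed substrate at 4.00 h. Through s this gives an excess of 53.0%, and that flask's top stands at 52.1%.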